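The pyrrole (N1, formyl-bearing C2, tricosyl-bearing C3, C4–H, C5–H) has a bare C4–C5 edge. N1–C5–C4 can therefore come from an N-allyl group, and C3=C4 can be the alkene of a 3-pyrroline made by metathesis.
Cuts, in retrosynthetic order: N1–S (toluenesulfinic acid added back across N1–C2), CHO to CO2Et, C3=C4 (ring-closing metathesis), C3=CH2 to C3=O, C2–C3 (crossed Claisen acylation), N1–C5 (allylation).
Forward: glycine ethyl ester is tosylated and allylated, and its enolate is acylated by tetracosanoyl chloride, which brings C3 and the whole C23 chain. The ketone is methylenated, and the only ring, the five-membered N-heterocycle, is then closed at C3=C4.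
The ester is taken to the aldehyde while nitrogen is still sulfonylated, which avoids hydride chemistry on an NH-pyrrole. DBU then expels toluenesulfinate from N1 and aromatises the ring without an oxidant.
Stereochemistry: the target has none. C2 is a racemic, transient centre that becomes planar in the last step, and the ring alkene is cis by ring size.

Key step: step 6

Remark: compounds 10–14 are handled as racemates at C2. Steps on C23-chain compounds are run at or above 0 °C wherever the chemistry allows, because such waxy materials leave solution in the cold.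

Step 1
Reactants: 1 glycine ethyl ester hydrochloride; 2 p-toluenesulfonyl chloride
Product: 3 ethyl N-tosylglycinate
Conditions: Et3N (2.2 equiv), CH2Cl2, 0 °C → rt
Reagents that add atoms: p-toluenesulfonyl chloride 2, Cc1ccc(cc1)S(=O)(=O)Cl
Why: N-sulfonylation of the liberated primary amine is much faster than any attack on the ester and stops at the monosulfonamide, whose acidic N–H prepares the next step.

Step 2
Reactants: 3 ethyl N-tosylglycinate; 4 allyl bromide
Product: 5 ethyl N-allyl-N-tosylglycinate
Conditions: K2CO3 (1.5 equiv), DMF, rt
Reagents that add atoms: allyl bromide 4, C=CCBr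
Why: SN2 N-alkylation, in which carbonate deprotonates only the sulfonamide N–H and the nitrogen anion displaces bromide from the allylic halide, the α-CH2 being too weakly acidic to compete.

Step 3
Reactants: 6 tetracosanoic acid
Product: 7 tetracosanoyl chloride
Conditions: (COCl)2 (1.5 equiv), DMF (cat.), CH2Cl2, rt → 40 °C
Reagents that add atoms: oxalyl chloride, ClC(=O)C(=O)Cl
Why: Acid chloride formation through the catalytic chloroiminium salt from DMF gives only gaseous by-products, so 7 can be used after evaporation.

Step 4
Reactants: 5 ethyl N-allyl-N-tosylglycinate; 7 tetracosanoyl chloride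
Product: 10 ethyl 2-[allyl(tosyl)amino]-3-oxohexacosanoate (racemic), via glycinate lithium enolate 8 (not isolated), via keto ester lithium enolate 9 (not isolated)
Conditions: 5 (2.1 equiv), LiN(SiMe3)2 (2.1 equiv), THF, −78 °C; 7 (1.0 equiv, THF solution kept at rt, slow addition), −78 → −30 °C; AcOH
Reagents that add atoms: lithium bis(trimethylsilyl)amide, [Li+].C[Si](C)(C)[N-][Si](C)(C)C (supplies only the lithium of 8 and 9)
Why: Crossed Claisen C-acylation of a preformed lithium ester enolate by an acid chloride is fast in the cold, the second equivalent of 8 takes up the acidic proton of the product as 9 so that double acylation is blocked, and C2 arises as a racemic centre that is erased in step 9.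

Step 5
Reactants: 10 ethyl 2-[allyl(tosyl)amino]-3-oxohexacosanoate
Product: 11 ethyl 2-[allyl(tosyl)amino]-3-methylidenehexacosanoate (racemic)
Conditions: Zn, CH2Br2, TiCl4, THF, −40 → 5 °C (reagent aged 3 d); then 10, CH2Cl2, 0 °C → rt
Reagents that add atoms: dibromomethane, BrCBr
Why: Lombardo methylenation, whose geminal dizinc/titanium methylene reagent is oxophilic but barely basic, takes ketones in preference to esters and sulfonamides, tolerates enolisable substrates, and works at room temperature without a base that could move the new alkene into conjugation or disturb C2–H.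

Step 6
Reactants: 11 ethyl 2-[allyl(tosyl)amino]-3-methylidenehexacosanoate
Product: 12 ethyl 1-tosyl-3-tricosyl-2,5-dihydro-1H-pyrrole-2-carboxylate (racemic)
Conditions: RuCl2(=CHPh)(PCy3)(SIMes) (second-generation Grubbs catalyst, 5 mol %), 1,4-benzoquinone (10 mol %), CH2Cl2 (0.01 M), 40 °C, Ar
Reagents that add atoms: none
Why: Ring-closing olefin metathesis by the Chauvin mechanism: the ruthenium benzylidene first exchanges with the unhindered monosubstituted N-allyl alkene, the tethered alkylidene then adds to the 1,1-disubstituted C3 methylidene in an intramolecular [2+2], and cycloreversion of the ruthenacyclobutane leaves the C3=C4 bond and Ru=CH2, which carries the chain on and ends up as ethene. The closest known reactions are the closures of N-allyl-N-methallyl sulfonamides and of N-allylated aza-Baylis–Hillman adducts to trisubstituted N-sulfonyl-3-pyrrolines with N-heterocyclic-carbene ruthenium catalysts. The single ring formed is the five-membered N1–C2–C3–C4–C5 ring, closed from a 1,6-diene by joining the two internal alkene carbons, so the new alkene is cis by ring size and lies between C3 and C4 by construction, with the tricosyl chain next to the ester-bearing carbon. No stereocentre is created, and racemic C2 is a spectator under the neutral conditions. The selectivity needed is ring closure over cross metathesis and over alkene migration: high dilution, the C2 branching and sulfonamide geometry that hold the two alkenes close, the reluctance of the 1,1-disubstituted alkene to dimerise and the escape of ethene at reflux secure the first, and benzoquinone, which intercepts ruthenium hydrides, secures the second. The electron-poor sulfonamide nitrogen does not bind ruthenium, so no catalyst is lost to chelation.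

Step 7
Reactants: 12 ethyl 1-tosyl-3-tricosyl-2,5-dihydro-1H-pyrrole-2-carboxylate
Product: 13 (1-tosyl-3-tricosyl-2,5-dihydro-1H-pyrrol-2-yl)methanol (racemic)
Conditions: LiBH4 (2 equiv), THF, 0 °C → rt
Reagents that add atoms: none
Why: Borohydride reduction of an ester activated by the neighbouring sulfonamide, with a reagent that leaves the sulfonamide and the trisubstituted alkene alone and is too weakly basic to start the sulfinate elimination.

Step 8
Reactants: 13 (1-tosyl-3-tricosyl-2,5-dihydro-1H-pyrrol-2-yl)methanol
Product: 14 1-tosyl-3-tricosyl-2,5-dihydro-1H-pyrrole-2-carbaldehyde (racemic, used crude)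
Conditions: Dess–Martin periodinane (1.3 equiv), CH2Cl2, 0 °C → rt
Reagents that add atoms: none
Why: Dess–Martin oxidation stops at the aldehyde under base-free conditions at room temperature, where the waxy substrate stays dissolved and the acidic C2–H of the product is not touched.

Step 9
Reactants: 14 1-tosyl-3-tricosyl-2,5-dihydro-1H-pyrrole-2-carbaldehyde
Product: 16 3-tricosyl-1H-pyrrole-2-carbaldehyde (target), via 2H-pyrrole tautomer 15 (not isolated)
Conditions: DBU (2.5 equiv), THF, 0 °C → rt
Reagents that add atoms: none
Why: E1cB-type 1,2-elimination in which DBU removes the C2–H (acidified by the formyl group, the C3=C4 alkene and the sulfonamide nitrogen), the carbanion expels toluenesulfinate from N1 to give 15, and a base-mediated proton shift from C5 to nitrogen delivers the aromatic ring, as known for N-sulfonyl-3-pyrrolines that carry a carbonyl group at C2.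

Compound list
1 | glycine ethyl ester hydrochloride | Cl.NCC(=O)OCC | starting material
2 | p-toluenesulfonyl chloride | Cc1ccc(cc1)S(=O)(=O)Cl | starting material
3 | ethyl N-tosylglycinate | CCOC(=O)CNS(=O)(=O)c1ccc(C)cc1 | intermediate
4 | allyl bromide | C=CCBr | starting material
5 | ethyl N-allyl-N-tosylglycinate | CCOC(=O)CN(CC=C)S(=O)(=O)c1ccc(C)cc1 | intermediate
6 | tetracosanoic acid | CCCCCCCCCCCCCCCCCCCCCCCC(=O)O | starting material
7 | tetracosanoyl chloride | CCCCCCCCCCCCCCCCCCCCCCCC(=O)Cl | intermediate
8 | lithium enolate of ethyl N-allyl-N-tosylglycinate (not isolated) | CCOC([O-])=CN(CC=C)S(=O)(=O)c1ccc(C)cc1.[Li+] | intermediate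
9 | lithium enolate of ethyl 2-[allyl(tosyl)amino]-3-oxohexacosanoate (not isolated) | CCCCCCCCCCCCCCCCCCCCCCCC([O-])=C(C(=O)OCC)N(CC=C)S(=O)(=O)c1ccc(C)cc1.[Li+] | intermediate
10 | ethyl 2-[allyl(tosyl)amino]-3-oxohexacosanoate (racemic) | CCCCCCCCCCCCCCCCCCCCCCCC(=O)C(C(=O)OCC)N(CC=C)S(=O)(=O)c1ccc(C)cc1 | intermediate
11 | ethyl 2-[allyl(tosyl)amino]-3-methylidenehexacosanoate (racemic) | CCCCCCCCCCCCCCCCCCCCCCCC(=C)C(C(=O)OCC)N(CC=C)S(=O)(=O)c1ccc(C)cc1 | intermediate
12 | ethyl 1-tosyl-3-tricosyl-2,5-dihydro-1H-pyrrole-2-carboxylate (racemic) | CCCCCCCCCCCCCCCCCCCCCCCC1=CCN(S(=O)(=O)c2ccc(C)cc2)C1C(=O)OCC | intermediate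
13 | (1-tosyl-3-tricosyl-2,5-dihydro-1H-pyrrol-2-yl)methanol (racemic) | CCCCCCCCCCCCCCCCCCCCCCCC1=CCN(S(=O)(=O)c2ccc(C)cc2)C1CO | intermediate
14 | 1-tosyl-3-tricosyl-2,5-dihydro-1H-pyrrole-2-carbaldehyde (racemic) | CCCCCCCCCCCCCCCCCCCCCCCC1=CCN(S(=O)(=O)c2ccc(C)cc2)C1C=O | intermediate
15 | 4-tricosyl-2H-pyrrole-5-carbaldehyde (not isolated) | CCCCCCCCCCCCCCCCCCCCCCCC1=CCN=C1C=O | intermediate
16 | 3-tricosyl-1H-pyrrole-2-carbaldehyde | CCCCCCCCCCCCCCCCCCCCCCCc1cc[nH]c1C=O | target

Total step count: 9. Longest linear sequence: 8 steps (1, 2, 4, 5, 6, 7, 8, 9, from glycine ethyl ester hydrochloride 1).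

Steps most likely to fail

**Step 5 (methylenation).**
- Risk: methylene transfer may be outrun by conversion of the 1,3-dicarbonyl unit into an inert titanium or zinc enolate chelate. Reductive scission of the C2–N bond by residual zinc is a second possible drain.
- Fallback: it sets out from 10 and comes back at 11, replacing carbenoid transfer by addition and elimination.
- Me3SiCH2MgCl/CeCl3 (THF, −78 → 0 °C) is a reagent of very low basicity, of the kind known to add to 1,3-dicarbonyl compounds. It should give ethyl 2-[allyl(tosyl)amino]-3-hydroxy-3-[(trimethylsilyl)methyl]hexacosanoate F1.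
- Catalytic H2SO4 in THF at room temperature should then bring about the acid branch of the Peterson elimination. Only the methylidene can form, because silicon fixes the position of the new double bond.

**Step 4 (enolate acylation).**
- Risk: the waxy acid chloride may leave solution at −78 °C, so that acylation sets in only on warming. By then the enolate may already be decaying by loss of sulfinate or by a [2,3]-shift of the allyl group. O-acylation is a further drain.
- Fallback: it sets out from 7 and 2 and comes back at 10. It builds the keto ester first, brings in nitrogen as a nucleophile, and runs entirely at or above 0 °C.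
- 2 with allylamine and Et3N in CH2Cl2 should give N-allyl-4-methylbenzenesulfonamide F2.
- 7 with KO2CCH2CO2Et, MgCl2 and Et3N in THF–MeCN should give, after decarboxylation on acidic work-up, ethyl 3-oxohexacosanoate F3.
- SO2Cl2 in CH2Cl2 at 0 °C should monochlorinate C2 to ethyl 2-chloro-3-oxohexacosanoate F4.
- Displacement of chloride by F2 with K2CO3 in DMF at room temperature should deliver 10.

**Step 9 (sulfinate loss from the aldehyde).**
- Risk: the C2 carbanion may be reprotonated at C4, which moves the alkene into conjugation with the formyl group and slows the departure of sulfinate. The enolisable aldehyde may also self-condense before aromatisation.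
- Fallback: it sets out from 12 and comes back at 16. It aromatises at the ester level first and adjusts the oxidation level afterwards.
- DBU in THF (rt → 50 °C) should convert 12, through ethyl 4-tricosyl-2H-pyrrole-5-carboxylate F5, into ethyl 3-tricosyl-1H-pyrrole-2-carboxylate F6.
- LiOH in THF–EtOH–H2O at 65 °C, followed by cold acidification, should give 3-tricosyl-1H-pyrrole-2-carboxylic acid F7.
- 1,1'-Carbonyldiimidazole in THF should activate it as 1H-imidazol-1-yl(3-tricosyl-1H-pyrrol-2-yl)methanone F8.
- MeNH(OMe)·HCl should turn F8 into N-methoxy-N-methyl-3-tricosyl-1H-pyrrole-2-carboxamide F9.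
- LiAlH4 (2 equiv, THF, 0 °C) should reduce this Weinreb amide to 16.

Further compounds
F1 | step 5 | ethyl 2-[allyl(tosyl)amino]-3-hydroxy-3-[(trimethylsilyl)methyl]hexacosanoate (racemic mixture of diastereomers) | CCCCCCCCCCCCCCCCCCCCCCCC(O)(C[Si](C)(C)C)C(C(=O)OCC)N(CC=C)S(=O)(=O)c1ccc(C)cc1
F2 | step 4 | N-allyl-4-methylbenzenesulfonamide | C=CCNS(=O)(=O)c1ccc(C)cc1
F3 | step 4 | ethyl 3-oxohexacosanoate | CCCCCCCCCCCCCCCCCCCCCCCC(=O)CC(=O)OCC
F4 | step 4 | ethyl 2-chloro-3-oxohexacosanoate (racemic) | CCCCCCCCCCCCCCCCCCCCCCCC(=O)C(Cl)C(=O)OCC
F5 | step 9 | ethyl 4-tricosyl-2H-pyrrole-5-carboxylate | CCCCCCCCCCCCCCCCCCCCCCCC1=CCN=C1C(=O)OCC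
F6 | step 9 | ethyl 3-tricosyl-1H-pyrrole-2-carboxylate | CCCCCCCCCCCCCCCCCCCCCCCc1cc[nH]c1C(=O)OCC
F7 | step 9 | 3-tricosyl-1H-pyrrole-2-carboxylic acid | CCCCCCCCCCCCCCCCCCCCCCCc1cc[nH]c1C(=O)O
F8 | step 9 | 1H-imidazol-1-yl(3-tricosyl-1H-pyrrol-2-yl)methanone | CCCCCCCCCCCCCCCCCCCCCCCc1cc[nH]c1C(=O)n1ccnc1
F9 | step 9 | N-methoxy-N-methyl-3-tricosyl-1H-pyrrole-2-carboxamide | CCCCCCCCCCCCCCCCCCCCCCCc1cc[nH]c1C(=O)N(C)OC
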